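If X is made from D by a first-order step, the X formed equals that rate constant times the time integral of [D], so that integral is the thing to reckon first.

    D → X (k1 = 5.3 × 10⁻⁴ s⁻¹)
    X → Z (k2 = 5.2 × 10⁻⁵ s⁻¹)
    Z → G (k3 = 0.0010 s⁻¹)
    G → J (k4 = 0.0015 s⁻¹)
    2 D → D2 (k5 = 0.0032 M⁻¹ s⁻¹)

- south-west: D 0.10 M; time 20 min; everything together in a closed stirred flask, run for 20 min
- north: D 0.10 M; one stirred flow tank at steady state, fed with the mixture as stated, mean residence time 20 min

- a species is counted by the D in it: one D2 counts as two
- a step written with two of one species runs at k times the square of its concentration and takes two of it each time
- the stated concentrations are those of everything mixed, before any reaction; amounts are the same in each set-up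
- run time (south-west): 20 min

- the set-up with the highest amount of X at the outlet or at the end, in percent of the D put in ("none" if the first two lie within 2 percentage points) (south-west / north / none)
- amount of X at the outlet or at the end, in percent of the D put in, south-west
- amount of X at the outlet or at the end, in percent of the D put in, north

My colleague and I dispute the vessels. Let a be the constant of D → X, b twice the constant of the pairing of D, and c the charged concentration. My colleague argues from the instantaneous selectivity S = a/(a + b[D]), the share of the D being lost that becomes X. The balance of tank north gives [D] = 0.0496 M, so S there is 62.5%, higher than the 45.3% of flask south-west at its start; my colleague backs the tank.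

I answer that a share must still be multiplied by what is lost, and I reckon the D-exposure share φ, which is a∫[D]dt/c, the part of the charge that has passed through D → X. Integrating the rate law of D for south-west gives φ = 37.3%. In north the integral is [D] times the residence time, so φ = 31.5%. The flask's φ is higher than the tank's, by 5.8 percentage points. The half-life of X by X → Z alone, 3.7 h, is longer than the 20 min, so I take φ as a close upper estimate of X.

The forecast sides with me: south-west, with 35.9% for south-west and 29.7% for north. Both are lower than my φ values, as it also charges the loss of X; of flask south-west it says: “X formed waits about 710 s on average”.

The simulation gives south-west, with 35.9% in south-west and 29.7% in north, which lie 1.4 points and 1.8 points under φ. My colleague's order holds at ten times the time: tank north at that residence time gives 47.3%, more than the 38.2% of flask south-west at that run time, where 0.0784% of the charge is then still D.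

For a flask like south-west charged with 0.17 M of D, φ comes to 32.9%. The computed X there is 31.7%, less than that φ.

Its constants were drawn at random within sensible limits; what happens was integrated by code.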